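## Structural features

The target is an achiral benzophenone built from three benzene rings. Ring A is 1,2,4,5-tetrasubstituted: C1 carries the ketone carbon, C2 a hydroxyl group hydrogen-bonded to that carbonyl, C4 a methoxy group and C5 a saturated three-carbon chain. Ring B, a 4-hydroxyphenyl group, sits on the ketone carbon, and ring C, a second 4-hydroxyphenyl group, ends the propyl chain. There are no stereocentres and no double-bond geometry, so no stereocentres stand next to each other and stereocontrol is not an issue. The sensitive functions are the three phenols (acidic towards organometallic reagents and activating their rings towards electrophiles), the single methyl ether that must stay distinct from them, and the diaryl ketone, which can suffer over-addition or over-reduction. The real difficulty is therefore placing four different substituents on ring A and attaching two further rings without disturbing the oxygen pattern. The feature exploited is that ring B and ring C are the same 4-oxygenated phenyl group, each joined by one C–C bond to a carbon that hangs on ring A (the carbonyl carbon at C1 and the terminal CH2 of the C5 chain). A single aryl nucleophile can therefore supply both rings to a ring A fragment that is electrophilic at these two carbons.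

## Logic of the disconnections

18 back to 17: the three phenolic O–H bonds (ring A C2, ring B C4, ring C C4) are replaced by O–CH2OCH3 acetal bonds. Free phenols would destroy an arylzinc reagent, and one common acid-labile group lets a single final step free all three while the C4 methyl ether, which is not an acetal, stays. This reduces the problem of telling one OMe from three OH to a choice of protecting group. The forward step must cleave aryl acetals without demethylation and without alkylating the electron-rich rings.

17 back to 10 and 14: two C–C bonds are cut, carbonyl carbon to ring B and terminal chain CH2 to ring C. Both cuts release the same aryl anion equivalent because the two rings are identical. 17 therefore falls into one ring A piece, 10, electrophilic at an acyl carbon (thioester) and at a primary sp3 carbon (bromide), and two molecules of 14. Two of the three rings then come from one reagent and the remaining piece holds a single ring. The forward step asks one palladium catalyst to turn over on an acyl–sulfur bond and on an unactivated primary C–Br bond, to stop at the ketone, and to avoid beta-hydride elimination in the chain.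

14 back to 12 and 11: the C–Zn bond is traced to the C–Br bond of 12, by way of the magnesium compound 13, and the acetal O–C bond of 12 to the phenol 11. Zinc is the final metal because only it tolerates a thioester and a ketone. The demand is complete transmetalation, since any arylmagnesium species left over would add to carbonyl groups in the key step.

10 back to 9: the C–Br bond is traced to a C–OH bond. A primary bromide would not survive hydroxide, so it is made after every basic step and the alcohol carries that carbon until then. The forward step must be a neutral substitution that spares the thioester and the acetal.

9 back to 7 and 8: the acyl C–S bond is cut. The thioester is placed late because it would be hydrolysed by the base of the preceding step and could interfere with the palladium chemistry there. The demand is that acylation of sulfur must win over acylation of the free primary hydroxyl of 7.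

7 back to 3 and 4: the ring A C5–CH2 bond is cut, and the acid and alcohol are taken back to the two ester groups of 6. An sp2–sp3 coupling of the aryl iodide 3 with the borane 5, made from alkene 4, brings in the complete saturated chain with oxygen on its last carbon, so nothing has to be reduced afterwards. The fragment is thereby reduced to a halogenated salicylate and a three-carbon alkene. Boron must go to the terminal carbon, the alkylpalladium intermediate must couple and not eliminate, and the hydrolysis that follows in the same flask must spare the acetal.

3 back to 2 and 1: the acetal O–C bond on C2 and then the C5–I bond are removed. 1 already holds the C1 carboxyl carbon, the C2 oxygen and the C4 methoxy group in the right relationship, so ring A is never constructed and only one position has to be functionalised. The demand is iodination at C5 and not at C3.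

## Other disconnections considered

Alternative 1: The cut takes ring B apart at its two ortho–meta bonds, so ring B is made and not attached. In the forward direction 6-{3-[4-(benzyloxy)phenyl]propyl}-7-methoxy-4-oxo-4H-chromene-3-carbaldehyde A2 would react with dimethyl 3-oxopentanedioate A3 under an amine base. Conjugate addition at the pyranone C2, opening of the pyranone (which frees the ring A C2 phenol), condensation of the second methylene with the formyl group and aromatisation would give dimethyl 5-(5-{3-[4-(benzyloxy)phenyl]propyl}-2-hydroxy-4-methoxybenzoyl)-2-hydroxybenzene-1,3-dicarboxylate A1.
- In its favour: the key step needs no metal, it is a known reaction type for 3-formylchromones and so better precedented than the chosen key step, and the C2 hydroxyl needs no protecting group. On these three points the alternative is the better plan.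
- Against it here: ring B arrives with two ester groups flanking its hydroxyl that the target lacks. Hydrolysis, a double decarboxylation of a hydroxy-isophthalic acid under forcing conditions, and debenzylation stand between A1 and the target. A2 must also be built beforehand with the chain and ring C already on it, so attaching ring C remains a separate problem.
- Structure: the alternative constructs a ring that can be bought and then removes two carbons from it; the chosen plan adds rings B and C intact and uses their identity.
- Mechanism: a base-mediated condensation cascade is more predictable than a double cross-coupling that has not been run as one operation.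
- Step economy: three or more operations follow the key step of the alternative against one in the chosen plan, and the way to A2 is likely to be as long as the way to 10.
- On ring A regiochemistry the two plans are equal, since both carry the pattern in from a preformed ring.

Alternative 2: The cut lies between the first and second carbons of the chain, together with a temporary O–C bond from the ring A C4 oxygen to the carbon that bears ring C. Heating [4-(tert-butoxy)phenyl][2,4-dihydroxy-5-(hydroxymethyl)phenyl]methanone A5 would expel water to form an ortho-quinone methide across C4 and C5. This would add to 1-(tert-butoxy)-4-ethenylbenzene A6 in a hetero-Diels–Alder reaction with inverse electron demand to give racemic [4-(tert-butoxy)phenyl]{2-[4-(tert-butoxy)phenyl]-7-hydroxychroman-6-yl}methanone A4.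
- In its favour: no metal or organometallic reagent; regiochemistry fixed by the polarity of the partners (the electron-rich alkene terminus bonds to the methylene carbon); an acyl group para to the quinone methide oxygen that should make the heterodiene more electrophilic; and a chelated C2 hydroxyl that can stay unprotected. On the last point the alternative is the better plan.
- Against it here: A4 contains a chroman ring and a stereocentre that the target lacks. The benzylic C–O bond must be cleaved reductively without reducing the diaryl ketone, the freed C4 phenol must be methylated in the presence of the C2 phenol (helped by chelation of the latter), and the tert-butyl ethers must come off, three operations after the key step. The tert-butyl ethers may not tolerate the temperature of the dehydration, and rings B and C enter in separate operations.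
- Structure: the alternative makes and then destroys a ring and a stereocentre and introduces the methyl ether late; the chosen plan inherits the methyl ether from the starting salicylate.
- Mechanism: a pericyclic step with inherent regiocontrol is at least the equal of the chosen coupling in predictability.
- Step economy: the chosen plan is shorter after the key step (one operation against three) and uses one reagent for two rings.

Alternative 3: The cut opens ring A at C1–C2 and C5–C6, so ring A is assembled from a four-carbon diene and a two-carbon alkyne. {[7-[4-(benzyloxy)phenyl]-1,3-dimethoxyhepta-1,3-dien-1-yl]oxy}(trimethyl)silane A8 would add to 1-[4-(benzyloxy)phenyl]prop-2-yn-1-one A9. The nucleophilic chain-bearing diene terminus would bond to the alkyne CH and the ketene acetal carbon to the acyl-bearing carbon. Loss of methanol and of the silyl group would aromatise the adduct to [4-(benzyloxy)phenyl](5-{3-[4-(benzyloxy)phenyl]propyl}-2-hydroxy-4-methoxyphenyl)methanone A7.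
- In its favour: it is convergent, all four ring A substituents are placed by the polarity of the two partners, A7 already has the free C2 hydroxyl and the methyl ether, and one hydrogenolysis leads to the target. After the key step it is the equal of the chosen plan (one operation each), and in protecting-group economy on ring A it is the better.
- Against it here: A8 is a hydrolytically sensitive ketene acetal that has to be made, as a mixture of double-bond isomers, from an enoate already carrying the chain and ring C. Substitution at its reacting terminus slows the cycloaddition, and A9 is a terminal ynone prone to polymerisation. Aromatisation has to expel methanol and not silanol, or C2 ends as a methyl ether. The benzyl ethers must be hydrogenolysed next to a diaryl ketone.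
- Structure: the alternative builds a ring that is commercially available with the right oxygen pattern and does not use the identity of rings B and C.
- Mechanism: it is a known type of benzannulation with built-in regiocontrol, better precedented than the chosen double coupling, but the direction of its aromatisation is not guaranteed.
- Step economy: each of its two partners needs its own multi-step preparation, so the overall count is expected to exceed that of the chosen plan although the end game is equally short.

Key step: step 8

Remarks on the chemistry:
- The structures of 10, 14 and 17 were checked atom by atom against the target (ring A: C1 acyl, C2 oxygen, C4 methoxy, C5 chain) and needed no correction.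
- It cannot be predicted which of the two bonds forms first in step 8, so both mono-coupled species are numbered (15 and 16); either one leads to 17.
- All compounds of the route are achiral.
- Ethanethiol (steps 4 and 8) is handled in a closed system vented through aqueous hypochlorite.

## Route

Step 1
Reactants: 1 methyl 2-hydroxy-4-methoxybenzoate
Product: 2 methyl 2-hydroxy-5-iodo-4-methoxybenzoate
Conditions: NIS, TFA (cat.), MeCN, rt
Reagents that add atoms: N-iodosuccinimide, O=C1CCC(=O)N1I
Why: Electrophilic aromatic iodination; C5 is para to the C2 hydroxyl and ortho to the C4 methoxy group and is less hindered than C3, which lies between both oxygens, while C6 is meta to both donors, so iodine should enter at C5. An aryl iodide is chosen so that the cross-coupling of this electron-rich ring in step 3 can run at moderate temperature.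

Step 2
Reactants: 2 methyl 2-hydroxy-5-iodo-4-methoxybenzoate
Product: 3 methyl 5-iodo-4-methoxy-2-(methoxymethoxy)benzoate
Conditions: CH2(OMe)2, AcCl, ZnBr2 (cat.), toluene, rt; then 2, iPr2NEt, 0 → 45 °C
Reagents that add atoms: dimethoxymethane, COCOC (it delivers the CH2OCH3 group by way of chloro(methoxy)methane, COCCl, formed in the flask)
Why: Williamson-type O-alkylation of the phenol with chloro(methoxy)methane gives the methoxymethyl ether; gentle warming is planned because the phenol is hydrogen-bonded to the ester carbonyl. The chloro ether is made in toluene from dimethoxymethane and acetyl chloride and consumed in the same flask, which avoids handling the neat carcinogen and its bis(chloromethyl) ether impurity; the excess is destroyed with aqueous ammonium chloride before work-up.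

Step 3
Reactants: 3 methyl 5-iodo-4-methoxy-2-(methoxymethoxy)benzoate; 4 prop-2-en-1-yl acetate (allyl acetate)
Product: 7 5-(3-hydroxypropyl)-4-methoxy-2-(methoxymethoxy)benzoic acid, via alkylborane 5 (not isolated), via acetoxy ester 6 (not isolated)
Conditions: 4, 9-BBN, THF, 0 °C → rt; then 3, PdCl2(dppf) (dppf = 1,1'-bis(diphenylphosphino)ferrocene), K3PO4 (aq), THF, 60 °C; then LiOH, MeOH/H2O, 60 °C; 1 M HCl to pH 3–4, 0 °C
Reagents that add atoms: lithium hydroxide, [Li+].[OH-] (its oxygen ends in the carboxyl group)
Why: Anti-Markovnikov hydroboration of the terminal alkene with 9-BBN puts boron on the terminal carbon, and the B-alkyl Suzuki–Miyaura coupling of this borane with the aryl iodide under PdCl2(dppf), whose wide bite angle favours reductive elimination over beta-hydride elimination, forms the C5–CH2 bond. Hydroxide added to the same flask then saponifies the methyl ester and the acetate, so the chain arrives at the alcohol oxidation state without a reduction step and without hydrogen gas. The methoxymethyl ether is stable to base, and the acidification is kept cold and mild.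

Step 4
Reactants: 7 5-(3-hydroxypropyl)-4-methoxy-2-(methoxymethoxy)benzoic acid; 8 ethanethiol
Product: 9 S-ethyl 5-(3-hydroxypropyl)-4-methoxy-2-(methoxymethoxy)benzothioate
Conditions: 8 (4 equiv), EDC·HCl, DMAP (cat.), CH2Cl2, 0 °C → rt
Reagents that add atoms: none
Why: Steglich-type thioesterification: the carbodiimide activates the acid and DMAP passes the acyl group on to the thiol. The thiol is the better nucleophile and is used in excess, which should suppress acylation of the free primary hydroxyl. The thioester is introduced only now because it would not survive the aqueous base of step 3.

Step 5
Reactants: 9 S-ethyl 5-(3-hydroxypropyl)-4-methoxy-2-(methoxymethoxy)benzothioate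
Product: 10 S-ethyl 5-(3-bromopropyl)-4-methoxy-2-(methoxymethoxy)benzothioate
Conditions: CBr4, PPh3, CH2Cl2, 0 °C
Reagents that add atoms: carbon tetrabromide, BrC(Br)(Br)Br
Why: Appel reaction: the alkoxyphosphonium ion formed from the primary alcohol is displaced by bromide under essentially neutral conditions that leave the thioester and the acetal untouched. The bromide is made last because it would not survive saponification.

Step 6
Reactants: 11 4-bromophenol
Product: 12 1-bromo-4-(methoxymethoxy)benzene
Conditions: CH2(OMe)2, AcCl, ZnBr2 (cat.), toluene, rt; then 11, iPr2NEt, 0 °C → rt
Reagents that add atoms: dimethoxymethane, COCOC (it delivers the CH2OCH3 group by way of chloro(methoxy)methane, COCCl, formed in the flask)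
Why: O-Alkylation as in step 2, here on an unhindered phenol. The acetal masks the acidic proton for the organometallic steps and is removed at the end by the same acid as the ring A acetal.

Step 7
Reactants: 12 1-bromo-4-(methoxymethoxy)benzene
Product: 14 [4-(methoxymethoxy)phenyl]zinc bromide, via Grignard reagent 13 (not isolated)
Conditions: Mg, I2 (cat.), THF, 40 °C; then ZnBr2 (1.1 equiv), THF, 0 °C → rt; used as a titrated solution
Reagents that add atoms: zinc bromide, Br[Zn]Br
Why: Magnesium insertion into the aryl bromide (Grignard formation) is followed by transmetalation to zinc; a slight excess of ZnBr2 ensures that no arylmagnesium species, which would add to the thioester or the ketone, remains. Magnesium insertion avoids an alkyllithium reagent and cryogenic conditions, and the MgBr2 formed should assist the later transfer of the aryl group from zinc to palladium.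

Step 8
Reactants: 10 S-ethyl 5-(3-bromopropyl)-4-methoxy-2-(methoxymethoxy)benzothioate; 14 [4-(methoxymethoxy)phenyl]zinc bromide
Product: 17 [4-methoxy-2-(methoxymethoxy)-5-{3-[4-(methoxymethoxy)phenyl]propyl}phenyl][4-(methoxymethoxy)phenyl]methanone, via bromo ketone 15 (not isolated), via arylpropyl thioester 16 (not isolated)
Conditions: 14 (3 equiv), PdCl2(IPr)(3-chloropyridine) (4 mol %), LiBr, THF/DMI (2:1), rt → 45 °C; IPr = 1,3-bis(2,6-diisopropylphenyl)imidazol-2-ylidene, DMI = 1,3-dimethylimidazolidin-2-one
Reagents that add atoms: none
Why: Proposed new method: a single palladium–carbene catalyst is asked to perform an acyl coupling and an alkyl coupling on the same molecule; the closest known reaction types are the Fukuyama coupling of thioesters with organozinc reagents and the Negishi coupling of unactivated primary alkyl bromides with arylzinc halides under PdCl2(IPr)(3-chloropyridine), each established separately. The arylzinc reduces the divalent palladium precatalyst to zerovalent palladium carrying one IPr ligand. In one cycle this inserts into the acyl–sulfur bond, the arylzinc transfers its aryl group while zinc takes up the thiolate, and reductive elimination gives the diaryl ketone. In the other cycle the electron-rich metal adds to the primary C–Br bond in an SN2-like manner, transmetalation follows, and the bulk of IPr makes reductive elimination outrun beta-hydride elimination, forming the CH2–aryl bond. No ring closes and no stereocentre is created, so neither a mode of closure nor a controlling element has to be specified. The selectivity needed is chemoselectivity: the arylzinc halide does not add to the ketone it forms, the ring A phenol is masked as an acetal so that it cannot protonate the reagent, and the thiolate is held on zinc as a weak nucleophile that should not displace the bromide. Because rings B and C are the same aryl group, either mono-coupled intermediate (15 or 16) converges on 17, the order of the two events is irrelevant, and the excess of 14 drives both to completion.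

Step 9
Reactants: 17 [4-methoxy-2-(methoxymethoxy)-5-{3-[4-(methoxymethoxy)phenyl]propyl}phenyl][4-(methoxymethoxy)phenyl]methanone
Product: 18 {2-hydroxy-5-[3-(4-hydroxyphenyl)propyl]-4-methoxyphenyl}(4-hydroxyphenyl)methanone
Conditions: conc. HCl, MeOH/THF, 45 °C
Reagents that add atoms: none
Why: Acid-catalysed acetal exchange with methanol removes all three methoxymethyl groups as dimethoxymethane; the aryl methyl ether and the diaryl ketone are inert under these conditions. Methanol as solvent traps the formaldehyde equivalent, so it should not alkylate the electron-rich rings.

## Compound list

1 | methyl 2-hydroxy-4-methoxybenzoate | COC(=O)c1ccc(OC)cc1O | starting material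
2 | methyl 2-hydroxy-5-iodo-4-methoxybenzoate | COC(=O)c1cc(I)c(OC)cc1O | intermediate
3 | methyl 5-iodo-4-methoxy-2-(methoxymethoxy)benzoate | COC(=O)c1cc(I)c(OC)cc1OCOC | intermediate
4 | prop-2-en-1-yl acetate (allyl acetate) | CC(=O)OCC=C | starting material
5 | 3-(9-borabicyclo[3.3.1]nonan-9-yl)propyl acetate | CC(=O)OCCCB1C2CCCC1CCC2 | intermediate (not isolated)
6 | methyl 5-[3-(acetyloxy)propyl]-4-methoxy-2-(methoxymethoxy)benzoate | COC(=O)c1cc(CCCOC(C)=O)c(OC)cc1OCOC | intermediate (not isolated)
7 | 5-(3-hydroxypropyl)-4-methoxy-2-(methoxymethoxy)benzoic acid | OCCCc1cc(C(=O)O)c(OCOC)cc1OC | intermediate
8 | ethanethiol | CCS | starting material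
9 | S-ethyl 5-(3-hydroxypropyl)-4-methoxy-2-(methoxymethoxy)benzothioate | CCSC(=O)c1cc(CCCO)c(OC)cc1OCOC | intermediate
10 | S-ethyl 5-(3-bromopropyl)-4-methoxy-2-(methoxymethoxy)benzothioate | CCSC(=O)c1cc(CCCBr)c(OC)cc1OCOC | intermediate (ring A precursor of the key step)
11 | 4-bromophenol | Oc1ccc(Br)cc1 | starting material
12 | 1-bromo-4-(methoxymethoxy)benzene | COCOc1ccc(Br)cc1 | intermediate
13 | [4-(methoxymethoxy)phenyl]magnesium bromide | COCOc1ccc([Mg]Br)cc1 | intermediate (not isolated)
14 | [4-(methoxymethoxy)phenyl]zinc bromide | COCOc1ccc([Zn]Br)cc1 | intermediate (aryl precursor of the key step, used in solution)
15 | [5-(3-bromopropyl)-4-methoxy-2-(methoxymethoxy)phenyl][4-(methoxymethoxy)phenyl]methanone | COCOc1ccc(cc1)C(=O)c1cc(CCCBr)c(OC)cc1OCOC | intermediate (not isolated)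
16 | S-ethyl 4-methoxy-2-(methoxymethoxy)-5-{3-[4-(methoxymethoxy)phenyl]propyl}benzothioate | CCSC(=O)c1cc(CCCc2ccc(OCOC)cc2)c(OC)cc1OCOC | intermediate (not isolated)
17 | [4-methoxy-2-(methoxymethoxy)-5-{3-[4-(methoxymethoxy)phenyl]propyl}phenyl][4-(methoxymethoxy)phenyl]methanone | COCOc1ccc(CCCc2cc(C(=O)c3ccc(OCOC)cc3)c(OCOC)cc2OC)cc1 | intermediate (product of the key step)
18 | {2-hydroxy-5-[3-(4-hydroxyphenyl)propyl]-4-methoxyphenyl}(4-hydroxyphenyl)methanone | COc1cc(O)c(C(=O)c2ccc(O)cc2)cc1CCCc1ccc(O)cc1 | target

## Step count and least certain steps

Total step count: 9. Longest linear sequence: 7 steps (steps 1, 2, 3, 4, 5, 8, 9); the arylzinc branch (steps 6 and 7) joins at step 8.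

Step 8 (key step, bears the label "Proposed new method:"). Most likely to go wrong: poisoning of the palladium–carbene catalyst by the zinc thiolate released in the acyl coupling, so that the slower of the two couplings stalls. Beta-hydride elimination from the alkylpalladium intermediate and displacement of bromide by thiolate could also compete. The fallback separates the two events and uses only known chemistry. It sets out from 10: a Fukuyama coupling with 14 under PdCl2(PPh3)2 in THF/toluene at rt should engage only the thioester, because triphenylphosphine-ligated zerovalent palladium does not insert into an unactivated primary C–Br bond at this temperature. [5-(3-Bromopropyl)-4-methoxy-2-(methoxymethoxy)phenyl][4-(methoxymethoxy)phenyl]methanone 15 is then isolated and freed from sulfur by-products. A separate Negishi coupling of its primary bromide with 14 under PdCl2(IPr)(3-chloropyridine) and LiBr in THF/DMI comes back to the route at 17. This fallback makes no compound beyond the list (F0).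

Step 4. Most likely to go wrong: competing acylation of the free primary hydroxyl by the activated acid, leading to self-esterification and oligomers. The fallback removes the free hydroxyl before activation. It sets out from 7: silylation of both the alcohol and the acid with TBSCl and imidazole in DMF gives tert-butyldimethylsilyl 5-{3-[(tert-butyldimethylsilyl)oxy]propyl}-4-methoxy-2-(methoxymethoxy)benzoate F1. K2CO3 in aqueous methanol/THF cleaves only the labile silyl ester and gives 5-{3-[(tert-butyldimethylsilyl)oxy]propyl}-4-methoxy-2-(methoxymethoxy)benzoic acid F2. The same carbodiimide thioesterification with 8 gives S-ethyl 5-{3-[(tert-butyldimethylsilyl)oxy]propyl}-4-methoxy-2-(methoxymethoxy)benzothioate F3. Et3N·3HF in THF removes the silyl ether and comes back to the route at 9.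

Step 3. Most likely to go wrong: slow transfer of the alkyl group from boron to palladium on this electron-rich, ortho-substituted aryl iodide, so that protodeboronation and hydrodeiodination take over; loss of the acetal during acidification is a lesser concern. The fallback builds the chain by an sp–sp2 coupling and reduction. It sets out from 3: Sonogashira coupling with prop-2-yn-1-ol (PdCl2(PPh3)2, CuI, Et3N, THF, rt) gives methyl 5-(3-hydroxyprop-1-yn-1-yl)-4-methoxy-2-(methoxymethoxy)benzoate F4. Hydrogenation over palladium on carbon (H2, Pd/C, EtOAc) gives methyl 5-(3-hydroxypropyl)-4-methoxy-2-(methoxymethoxy)benzoate F5. Saponification with LiOH in aqueous THF/methanol comes back to the route at 7.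

Step 7. Most likely to go wrong: Wurtz-type homocoupling during the magnesium insertion, or incomplete transmetalation that leaves arylmagnesium species able to over-add in step 8. The fallback changes the metalation from insertion to halogen–metal exchange. It sets out from 12: bromine–lithium exchange with n-BuLi in THF at −78 °C gives [4-(methoxymethoxy)phenyl]lithium F6, which is transmetalated with ZnBr2 (−78 °C → rt) and comes back to the route at 14.

## Further compounds

F0 | step 8 | none | none
F1 | step 4 | tert-butyldimethylsilyl 5-{3-[(tert-butyldimethylsilyl)oxy]propyl}-4-methoxy-2-(methoxymethoxy)benzoate | COCOc1cc(OC)c(CCCO[Si](C)(C)C(C)(C)C)cc1C(=O)O[Si](C)(C)C(C)(C)C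
F2 | step 4 | 5-{3-[(tert-butyldimethylsilyl)oxy]propyl}-4-methoxy-2-(methoxymethoxy)benzoic acid | COCOc1cc(OC)c(CCCO[Si](C)(C)C(C)(C)C)cc1C(=O)O
F3 | step 4 | S-ethyl 5-{3-[(tert-butyldimethylsilyl)oxy]propyl}-4-methoxy-2-(methoxymethoxy)benzothioate | CCSC(=O)c1cc(CCCO[Si](C)(C)C(C)(C)C)c(OC)cc1OCOC
F4 | step 3 | methyl 5-(3-hydroxyprop-1-yn-1-yl)-4-methoxy-2-(methoxymethoxy)benzoate | COC(=O)c1cc(C#CCO)c(OC)cc1OCOC
F5 | step 3 | methyl 5-(3-hydroxypropyl)-4-methoxy-2-(methoxymethoxy)benzoate | COC(=O)c1cc(CCCO)c(OC)cc1OCOC
F6 | step 7 | [4-(methoxymethoxy)phenyl]lithium | COCOc1ccc([Li])cc1
A1 | alternative 1 | dimethyl 5-(5-{3-[4-(benzyloxy)phenyl]propyl}-2-hydroxy-4-methoxybenzoyl)-2-hydroxybenzene-1,3-dicarboxylate | COC(=O)c1cc(C(=O)c2cc(CCCc3ccc(OCc4ccccc4)cc3)c(OC)cc2O)cc(C(=O)OC)c1O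
A2 | alternative 1 | 6-{3-[4-(benzyloxy)phenyl]propyl}-7-methoxy-4-oxo-4H-chromene-3-carbaldehyde | O=Cc1coc2cc(OC)c(CCCc3ccc(OCc4ccccc4)cc3)cc2c1=O
A3 | alternative 1 | dimethyl 3-oxopentanedioate | COC(=O)CC(=O)CC(=O)OC
A4 | alternative 2 | [4-(tert-butoxy)phenyl]{2-[4-(tert-butoxy)phenyl]-7-hydroxychroman-6-yl}methanone (racemic) | O=C(c1ccc(OC(C)(C)C)cc1)c1cc2c(cc1O)OC(c1ccc(OC(C)(C)C)cc1)CC2
A5 | alternative 2 | [4-(tert-butoxy)phenyl][2,4-dihydroxy-5-(hydroxymethyl)phenyl]methanone | O=C(c1ccc(OC(C)(C)C)cc1)c1cc(CO)c(O)cc1O
A6 | alternative 2 | 1-(tert-butoxy)-4-ethenylbenzene | C=Cc1ccc(OC(C)(C)C)cc1
A7 | alternative 3 | [4-(benzyloxy)phenyl](5-{3-[4-(benzyloxy)phenyl]propyl}-2-hydroxy-4-methoxyphenyl)methanone | COc1cc(O)c(C(=O)c2ccc(OCc3ccccc3)cc2)cc1CCCc1ccc(OCc2ccccc2)cc1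
A8 | alternative 3 | {[7-[4-(benzyloxy)phenyl]-1,3-dimethoxyhepta-1,3-dien-1-yl]oxy}(trimethyl)silane (mixture of double-bond isomers) | COC(O[Si](C)(C)C)=CC(OC)=CCCCc1ccc(OCc2ccccc2)cc1
A9 | alternative 3 | 1-[4-(benzyloxy)phenyl]prop-2-yn-1-one | C#CC(=O)c1ccc(OCc2ccccc2)cc1
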